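**Retrosynthetic overview**
1. The target is opened at the ester (Steglich acylation of alcohol 8 with acid 9) and at C4, whose benzyl group is carried as an exocyclic C4=CH–Ar double bond. One final hydrogenation saturates it (sets C4) and frees both phenols.
2. The oxolane is the only ring made. It is closed at O1–C5 in an enantioselective palladium-catalysed [3+2] annulation of aldehyde 1 (gives O1 and C2) with the C3–C4–C5 unit of allylic carbonate 6. The same step makes C2–C3 and sets C2 and C3 (2,3-trans).
3. Enabling feature: ring carbon C4 and its benzyl CH2, raised one oxidation level to C4=CH–Ar, make the ring CH2 (C5) allylic and ionisable. The C3 side chain (CH2O-acyl), raised to the ester level, makes C3–H acidic. C3–C4(=CHAr)–C5 therefore behaves as an ester-substituted trimethylenemethane.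
4. Donor 6 comes from 1 and dimethyl succinate by Stobbe condensation, tert-butyl ester formation, selective reduction of the conjugated methyl ester and carbonate formation. Both guaiacyl rings come from 1.

Key step: step 5

Remark 1: the acyl stereocentre of the target reads as R, so (R)-2-methylbutanoic acid is used and is assumed to be a catalogue compound.
Remark 2: L1 is the (S)-BINOL-derived N,N-bis[(R)-1-phenylethyl]phosphoramidite or its mirror image. The sense of induction cannot be foretold for the new donor of step 5, so the route is written for the antipode that gives the (2R) ring.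

Step 1
Reactants: 1 4-(benzyloxy)-3-methoxybenzaldehyde; 2 dimethyl succinate
Product: 3 (3E)-4-[4-(benzyloxy)-3-methoxyphenyl]-3-(methoxycarbonyl)but-3-enoic acid
Conditions: NaOMe (2.2 equiv), MeOH, reflux; then aq. HCl
Reagents that add atoms: none
Why: Stobbe condensation, in which aldol addition, lactonisation to the paraconic ester and E1cB ring opening should give the half-ester with the free acid on the CH2 arm and the (E)-alkene (aryl trans to CO2Me).

Step 2
Reactants: 3 (3E)-4-[4-(benzyloxy)-3-methoxyphenyl]-3-(methoxycarbonyl)but-3-enoic acid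
Product: 4 4-tert-butyl 1-methyl (2E)-2-{[4-(benzyloxy)-3-methoxyphenyl]methylidene}butanedioate
Conditions: tert-butyl 2,2,2-trichloroacetimidate (2 equiv), cyclohexane/CH2Cl2, rt
Reagents that add atoms: tert-butyl 2,2,2-trichloroacetimidate, CC(C)(C)OC(=N)C(Cl)(Cl)Cl
Why: Imidate esterification, in which the acid protonates the imidate and takes up the tert-butyl group under mild conditions that leave the alkene geometry and the benzyl ether untouched.

Step 3
Reactants: 4 4-tert-butyl 1-methyl (2E)-2-{[4-(benzyloxy)-3-methoxyphenyl]methylidene}butanedioate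
Product: 5 tert-butyl (3E)-4-[4-(benzyloxy)-3-methoxyphenyl]-3-(hydroxymethyl)but-3-enoate
Conditions: iBu2AlH (2.3 equiv), CH2Cl2, −78 °C; aq. KNaC4H4O6 (potassium sodium tartrate) work-up
Reagents that add atoms: none
Why: Chemoselective 1,2-reduction of an ester, in which the conjugated methyl ester should go to the allylic alcohol while the bulky tert-butyl ester is spared at −78 °C.

Step 4
Reactants: 5 tert-butyl (3E)-4-[4-(benzyloxy)-3-methoxyphenyl]-3-(hydroxymethyl)but-3-enoate
Product: 6 tert-butyl (3E)-4-[4-(benzyloxy)-3-methoxyphenyl]-3-{[(tert-butoxycarbonyl)oxy]methyl}but-3-enoate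
Conditions: Boc2O (1.3 equiv), DMAP (10 mol%), Et3N, CH2Cl2, 0 °C to rt
Reagents that add atoms: di-tert-butyl dicarbonate, CC(C)(C)OC(=O)OC(=O)OC(C)(C)C
Why: DMAP-catalysed carbonate formation on the primary allylic alcohol, chosen because the tert-butyl carbonate releases tert-butoxide, the internal base of step 5.

Step 5
Reactants: 6 tert-butyl (3E)-4-[4-(benzyloxy)-3-methoxyphenyl]-3-{[(tert-butoxycarbonyl)oxy]methyl}but-3-enoate; 1 4-(benzyloxy)-3-methoxybenzaldehyde (1.5 equiv)
Product: 7 tert-butyl (2R,3R,4E)-2-[4-(benzyloxy)-3-methoxyphenyl]-4-{[4-(benzyloxy)-3-methoxyphenyl]methylidene}oxolane-3-carboxylate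
Conditions: Pd2(dba)3·CHCl3 (2.5 mol%), phosphoramidite L1 (10 mol%), 4 Å molecular sieves, toluene, 0 °C to rt
Reagents that add atoms: none
Why: Proposed new method: zerovalent palladium ionises the allylic carbonate of 6 to an η3-allylpalladium cation, CO2 is lost, and the tert-butoxide formed removes the C–H between the ester and the cationic allyl unit to give an ester-stabilised trimethylenemethane-type zwitterion, whose enolate carbon adds reversibly to the C=O of 1 before the alkoxide attacks the unsubstituted CH2 terminus of the allyl unit and closes O1–C5. The closest known reactions are the palladium–trimethylenemethane [3+2] cycloaddition with aryl aldehydes, which gives 2-aryl-4-methylene oxolanes enantioselectively with phosphoramidite ligands, and the carbonate-triggered deprotonative generation of acceptor-substituted trimethylenemethane donors; new here is the ester-stabilised donor with an aryl group on the alkylidene carbon combined with an aldehyde acceptor. The single ring closes by a 5-exo-tet-like attack of the alkoxide on the η3-allyl terminus anti to palladium, the closure that ends trimethylenemethane cycloadditions. C2 is set by the chiral ligand: because the aldol addition is reversible and the allyl faces interconvert by η3–η1–η3 isomerisation, all aldolate isomers and any E/Z mixture of 6 should be funnelled through the ligand-matched closure, and C3 follows as trans to the C2 aryl group, which is also the thermodynamic arrangement of this epimerisable centre. The step needs C–C bonding at the ester-bearing carbon (secured by the ester, which localises the charge there), attack of oxygen on the CH2 and not the aryl-bearing allyl terminus (secured by sterics and retained styrene conjugation, which also fixes the E geometry through the syn-aryl allyl complex), and no migration of the exocyclic double bond (low temperature, no added base).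

Step 6
Reactants: 7 tert-butyl (2R,3R,4E)-2-[4-(benzyloxy)-3-methoxyphenyl]-4-{[4-(benzyloxy)-3-methoxyphenyl]methylidene}oxolane-3-carboxylate
Product: 8 [(2R,3S,4E)-2-[4-(benzyloxy)-3-methoxyphenyl]-4-{[4-(benzyloxy)-3-methoxyphenyl]methylidene}oxolan-3-yl]methanol
Conditions: LiAlH4 (1.5 equiv), THF, −20 to 0 °C; aq. NaOH work-up
Reagents that add atoms: none
Why: Hydride reduction of the ester to the primary alcohol, which touches no stereocentre provided that reduction outpaces enolisation at C3, as expected at low temperature (the descriptor at C3 changes only through the priority rules).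

Step 7
Reactants: 8 [(2R,3S,4E)-2-[4-(benzyloxy)-3-methoxyphenyl]-4-{[4-(benzyloxy)-3-methoxyphenyl]methylidene}oxolan-3-yl]methanol; 9 (R)-2-methylbutanoic acid
Product: 10 [(2R,3S,4E)-2-[4-(benzyloxy)-3-methoxyphenyl]-4-{[4-(benzyloxy)-3-methoxyphenyl]methylidene}oxolan-3-yl]methyl (2R)-2-methylbutanoate
Conditions: DCC (1.3 equiv), DMAP (10 mol%), CH2Cl2, 0 °C to rt
Reagents that add atoms: none
Why: Steglich esterification of the primary alcohol, with catalytic DMAP at 0 °C to keep the α-stereocentre of the acid intact; acylation before step 8 also removes the surface-binding free hydroxyl that could deliver hydrogen to the wrong face.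

Step 8
Reactants: 10 [(2R,3S,4E)-2-[4-(benzyloxy)-3-methoxyphenyl]-4-{[4-(benzyloxy)-3-methoxyphenyl]methylidene}oxolan-3-yl]methyl (2R)-2-methylbutanoate
Product: 11 [(2R,3S,4S)-2-(4-hydroxy-3-methoxyphenyl)-4-[(4-hydroxy-3-methoxyphenyl)methyl]oxolan-3-yl]methyl (2R)-2-methylbutanoate
Conditions: H2 (1 atm), 10% Pd/C, EtOAc, rt, stopped after uptake of 3 equiv
Reagents that add atoms: none
Why: Heterogeneous catalytic hydrogenation should add H2 to the exocyclic C4=CH bond from the face opposite the adjacent C3 CH2O-acyl group, which allylic 1,3-strain with the cis aryl group holds pseudo-axial, so the new benzyl group ends cis to the C3 substituent and trans to the C2 aryl group (4S), while the same catalyst cleaves both benzyl aryl ethers by hydrogenolysis.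

**Compound list**
1 | 4-(benzyloxy)-3-methoxybenzaldehyde | O=Cc1ccc(OCc2ccccc2)c(OC)c1 | starting material
2 | dimethyl succinate | COC(=O)CCC(=O)OC | starting material
3 | (3E)-4-[4-(benzyloxy)-3-methoxyphenyl]-3-(methoxycarbonyl)but-3-enoic acid | OC(=O)C/C(=C\c1ccc(OCc2ccccc2)c(OC)c1)C(=O)OC | intermediate
4 | 4-tert-butyl 1-methyl (2E)-2-{[4-(benzyloxy)-3-methoxyphenyl]methylidene}butanedioate | CC(C)(C)OC(=O)C/C(=C\c1ccc(OCc2ccccc2)c(OC)c1)C(=O)OC | intermediate
5 | tert-butyl (3E)-4-[4-(benzyloxy)-3-methoxyphenyl]-3-(hydroxymethyl)but-3-enoate | CC(C)(C)OC(=O)C/C(=C\c1ccc(OCc2ccccc2)c(OC)c1)CO | intermediate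
6 | tert-butyl (3E)-4-[4-(benzyloxy)-3-methoxyphenyl]-3-{[(tert-butoxycarbonyl)oxy]methyl}but-3-enoate | CC(C)(C)OC(=O)C/C(=C\c1ccc(OCc2ccccc2)c(OC)c1)COC(=O)OC(C)(C)C | intermediate
7 | tert-butyl (2R,3R,4E)-2-[4-(benzyloxy)-3-methoxyphenyl]-4-{[4-(benzyloxy)-3-methoxyphenyl]methylidene}oxolane-3-carboxylate | CC(C)(C)OC(=O)[C@@H]1/C(=C\c2ccc(OCc3ccccc3)c(OC)c2)CO[C@H]1c1ccc(OCc2ccccc2)c(OC)c1 | intermediate
8 | [(2R,3S,4E)-2-[4-(benzyloxy)-3-methoxyphenyl]-4-{[4-(benzyloxy)-3-methoxyphenyl]methylidene}oxolan-3-yl]methanol | OC[C@@H]1/C(=C\c2ccc(OCc3ccccc3)c(OC)c2)CO[C@H]1c1ccc(OCc2ccccc2)c(OC)c1 | intermediate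
9 | (R)-2-methylbutanoic acid | CC[C@@H](C)C(=O)O | starting material
10 | [(2R,3S,4E)-2-[4-(benzyloxy)-3-methoxyphenyl]-4-{[4-(benzyloxy)-3-methoxyphenyl]methylidene}oxolan-3-yl]methyl (2R)-2-methylbutanoate | CC[C@@H](C)C(=O)OC[C@@H]1/C(=C\c2ccc(OCc3ccccc3)c(OC)c2)CO[C@H]1c1ccc(OCc2ccccc2)c(OC)c1 | intermediate
11 | [(2R,3S,4S)-2-(4-hydroxy-3-methoxyphenyl)-4-[(4-hydroxy-3-methoxyphenyl)methyl]oxolan-3-yl]methyl (2R)-2-methylbutanoate | CC[C@@H](C)C(=O)OC[C@@H]1[C@H](Cc2ccc(O)c(OC)c2)CO[C@H]1c1ccc(O)c(OC)c1 | target

**Step count**
Total steps: 8. Longest linear sequence: 8 (1 and 2 to 11).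

**Steps most likely to fail**

1. Step 5. The ester-stabilised zwitterion may fail to form, or may allylate itself instead of adding to the electron-rich aldehyde. Enantioselectivity may be low, and the exocyclic double bond may migrate into conjugation with the ester. The fallback uses known chemistry, sets out from 5 and comes back at 7.
   - 5 is silylated (TBSCl, imidazole, DMF) to silyl ether F1.
   - The lithium enolate of F1 (LiN(SiMe3)2, 2.1 equiv, THF, −78 °C) is C-acylated with 4-(benzyloxy)-3-methoxybenzoyl chloride to the racemic β-keto ester F2.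
   - Noyori-type asymmetric transfer hydrogenation with dynamic kinetic resolution (RuCl[(R,R)-TsDPEN](p-cymene), HCO2H/Et3N, CH2Cl2) should reduce the aryl ketone to the (R)-carbinol while the labile α-centre equilibrates, giving β-hydroxy ester F3.
   - Buffered desilylation (TBAF, AcOH, THF) gives diol F4.
   - Mitsunobu cyclodehydration (PPh3, DIAD, THF, 0 °C) activates the primary allylic alcohol, so the benzylic hydroxyl closes the same O1–C5 bond with retention at C2 and gives 7.
   - If the α-centre comes out as the other epimer, the 2,3-cis ester should equilibrate to 7 with catalytic DBU.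

2. Step 8. Facial selectivity may be poor, because the C2 aryl group on the other face competes with the C3 substituent. The double bond may migrate on the palladium surface before reduction, and the allylic or benzylic ring C–O bonds may undergo hydrogenolysis. The fallback sets out from 10 and comes back at 11.
   - The alkene alone is reduced by hydrogen-atom-transfer hydrogenation (Mn(dpm)3 with trivalent manganese, PhSiH3, tert-butyl hydroperoxide, isopropanol, rt). The bulky metal hydride should deliver hydrogen to C4 anti to the C3 substituent without touching benzyl ethers or ring C–O bonds, giving dibenzyl ether F5.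
   - The benzyl groups are then removed in a separate short hydrogenolysis (H2, Pd(OH)2/C, EtOAc) to give 11.

3. Step 3. Chemoselectivity between the two esters may be lost (over-reduction of the tert-butyl ester), or 5 may lactonise on work-up. The fallback sets out from 4 and comes back at 5.
   - LiOH (THF/H2O, rt) saponifies only the methyl ester to give acid F6.
   - BH3·SMe2 (THF, 0 °C) reduces the free carboxylic acid and not the tert-butyl ester, giving 5.

Further compounds
F1 | step 5 | tert-butyl (3E)-4-[4-(benzyloxy)-3-methoxyphenyl]-3-{[(tert-butyldimethylsilyl)oxy]methyl}but-3-enoate | CC(C)(C)OC(=O)C/C(=C\c1ccc(OCc2ccccc2)c(OC)c1)CO[Si](C)(C)C(C)(C)C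
F2 | step 5 | tert-butyl (3E)-2-[4-(benzyloxy)-3-methoxybenzoyl]-4-[4-(benzyloxy)-3-methoxyphenyl]-3-{[(tert-butyldimethylsilyl)oxy]methyl}but-3-enoate (racemic) | CC(C)(C)OC(=O)C(C(=O)c1ccc(OCc2ccccc2)c(OC)c1)/C(=C\c1ccc(OCc2ccccc2)c(OC)c1)CO[Si](C)(C)C(C)(C)C
F3 | step 5 | tert-butyl (2R,3E)-2-{(R)-[4-(benzyloxy)-3-methoxyphenyl](hydroxy)methyl}-4-[4-(benzyloxy)-3-methoxyphenyl]-3-{[(tert-butyldimethylsilyl)oxy]methyl}but-3-enoate | CC(C)(C)OC(=O)[C@@H]([C@@H](O)c1ccc(OCc2ccccc2)c(OC)c1)/C(=C\c1ccc(OCc2ccccc2)c(OC)c1)CO[Si](C)(C)C(C)(C)C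
F4 | step 5 | tert-butyl (2R,3E)-2-{(R)-[4-(benzyloxy)-3-methoxyphenyl](hydroxy)methyl}-4-[4-(benzyloxy)-3-methoxyphenyl]-3-(hydroxymethyl)but-3-enoate | CC(C)(C)OC(=O)[C@@H]([C@@H](O)c1ccc(OCc2ccccc2)c(OC)c1)/C(=C\c1ccc(OCc2ccccc2)c(OC)c1)CO
F5 | step 8 | [(2R,3S,4S)-2-[4-(benzyloxy)-3-methoxyphenyl]-4-{[4-(benzyloxy)-3-methoxyphenyl]methyl}oxolan-3-yl]methyl (2R)-2-methylbutanoate | CC[C@@H](C)C(=O)OC[C@@H]1[C@H](Cc2ccc(OCc3ccccc3)c(OC)c2)CO[C@H]1c1ccc(OCc2ccccc2)c(OC)c1
F6 | step 3 | (2E)-2-{[4-(benzyloxy)-3-methoxyphenyl]methylidene}-4-tert-butoxy-4-oxobutanoic acid | CC(C)(C)OC(=O)C/C(=C\c1ccc(OCc2ccccc2)c(OC)c1)C(=O)O
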